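(The runs come from a simulation on assumed constants; scatter was added.)

Every exchange takes up one incoming ligand, so each complex with four exchanged holds 4 of them.

common to all: starting complex 10 mM
- grey: incoming ligand 1.5 equiv; leaving ligand 0.50 equiv; the very flask that is asked about, followed so far
- red: incoming ligand 1.5 equiv; leaving ligand 0.25 equiv; run made earlier
- flask: incoming ligand 1.50 equiv; leaving ligand 0.500 equiv; time 40 h

The flask charges 1.50 equiv, so its ligand cap, the equivalents of incoming ligand divided by 4, is 37.5% of the starting complex. On this count incoming ligand is the limiting reagent.

| grey: time / h | grey: complex with four exchanged / % | red: time / min | red: complex with four exchanged / % |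
|---|---|---|---|
| 3.00 | 9.8 | 4.00 | 0 |
| 6.00 | 20.5 | 12.0 | 0.1 |
| 12.0 | 25.8 | 20.0 | 0.4 |
| 20.0 | 27.9 | 30.0 | 1.4 |
| 40.0 | 31.4 | 50.0 | 2.8 |

(standard deviation of a reading: 1 percentage point)

- what is added takes up no volume worth counting
- a reading or a percentage of complex with four exchanged counts all its forms, free or not

Grey is this very flask, read in hours, and its last reading is 31.4% at 40.0 h, 6.1 percentage points under the cap, with the scatter of a reading on it. Its readings rise more slowly later, by 11 points between 3.00 h and 6.00 h but by 3.5 points between 20.0 h and 40.0 h. Red is read in minutes and climbs from 0% to 2.8%, readings near the scatter that hint at a lag. So partly exchanged complexes may come first, and the cap is a bound, not a destination.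

- oak: at 40 h take out 90% of the leaving ligand then present, then wait 20 h
- alder: change nothing and wait 20 h more
- cedar: at 40 h add incoming ligand, 50.0% of the amount charged, then wait 20 h
- maple: at 40 h add starting complex, 50.0% of the amount charged, then wait 20 h

- complex with four exchanged, in percent of the starting complex first charged, at 40 h
- what to do for the largest gain in complex with four exchanged; "none" if nothing gains more than 2 percentage points (oak / alder / cedar / maple / none)
- complex with four exchanged present, in percent of the starting complex first charged, after alder
- complex with four exchanged present, in percent of the starting complex first charged, after maple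

Cedar lifts the cap to 56.2%. But oak, alder and maple add no incoming ligand, so their cap stays at 37.5%. The reckoning here therefore takes the grey reading for now and picks cedar.

The forecast gives 31.2% now, 33.4% after alder, 31.5% after maple, and cedar as best, reasoning that “Cedar raises the cap to 56% and restores free incoming ligand”.

The flask gives 31.1%, 31.7% after alder and 31.5% after maple. Cedar gains most, 11 points.

    starting complex + incoming ligand → leaving ligand + complex with one exchanged (k = 3.20 /M/min)
    complex with one exchanged + incoming ligand → leaving ligand + complex with two exchanged (k = 6.70 /M/min)
    complex with two exchanged + incoming ligand → leaving ligand + complex with three exchanged (k = 0.530 /M/min)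
    complex with three exchanged + incoming ligand → leaving ligand + complex with four exchanged (k = 3.70 /M/min)
    starting complex + complex with four exchanged ⇌ idle adduct, settled at all times (K = 130 /M)
    leaving ligand + starting complex → side product (k = 8.50 /M/min)

At 40.0 h the flask stands 6.4 points under its cap, with 0.940% of its incoming ligand free and complex with two exchanged at 9.67%. The neighbour with 2.50 equiv of incoming ligand has a cap of 62.5% and gives 51.7% at the same time, 11 points under it, with side product at 48.2% and 17% of its incoming ligand still free.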